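## The problem

The target (16) is a 2-aryl-3-methoxybenzofuran. Ring A of the benzofuran carries a free hydroxyl at C6 and a 3-methylbut-2-enyl (prenyl) group at the adjacent C5. The furan ring carries a methoxy group at C3, and ring B, joined through C1' to C2, is a 2-hydroxy-4-methoxyphenyl group. There is no stereocentre and the prenyl double bond has no geometry to set, so the task is one of regiochemistry and of telling four oxygen atoms apart: two phenols that must end free and two methyl ethers that must stay, one of them the enol-type ether at C3. The prenyl group has to arrive at C5 and not at C7, ortho to a phenol that must stay masked while the rest is built. The fragile parts are this ortho-prenylphenol (strong acid closes it to a 2,2-dimethylchroman; electrophilic halogen and hydrogenation attack the alkene) and the electron-rich 3-methoxy-2-arylbenzofuran (oxidants, or acid strong enough to hydrolyse the enol ether). The feature that opens a short route is the unit O1–C2–C3(OMe) fused to ring A: it corresponds to O1, C3 and C4(OMe) of a 4-methoxycoumarin. Contraction of such a coumarin bearing bromine at C3 would leave the old lactone carbonyl as a carboxyl group on C2, the very carbon to which ring B must be attached.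

## Retrosynthesis

**Unmasking the phenols (16 from 15).** The last operation should only uncover O6 and O2', so the two O–CH2OMe bonds of the bis(methoxymethyl) ether 15 are cut. Methoxymethyl (MOM) is preferred over benzyl (hydrogenolysis would reduce the prenyl alkene), over silyl (would not survive the alkoxide and hydroxide of the ring contraction) and over methyl (indistinguishable from the two methyl ethers that stay). Both phenols carry the same group, so one mild acid treatment should free both.

**Detaching ring B (15 from 12 and 14).** The C2–C1' bond is cut. This is preferred to any cut through ring B itself because the 2-hydroxy-4-methoxyphenyl unit is available as 2-bromo-5-methoxyphenol (13), one protection step from bromide 14. The benzofuran partner is the 2-carboxylic acid 12, whose carboxyl group serves as the leaving group in a palladium-catalysed decarboxylative arylation. No separate decarboxylation, halogenation or metalation of C2 is then needed. The forward reaction must tolerate two acetals and a trisubstituted alkene and must couple at C2 only; the C3 methoxy group blocks the neighbouring position.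

**Ring contraction (12 from 9, the key cut).** The furan ring is opened at O1–C2 and O1 is reconnected to the carboxyl carbon, which turns acid 12 into 3-bromo-4-methoxycoumarin 9. In the forward sense base opens the lactone to the bromoacrylate phenoxide 10, the phenoxide displaces the vinylic bromide to give ester 11, and saponification gives 12. This cut is preferred to the other furan-ring disconnections (C2=C3 by olefination, C3–C3a by acylation) for two reasons: the precursor is a coumarin made by one classical condensation, and the extruded carbon ends up exactly where the aryl group is needed. The demand on the forward step is that closure at the bromine-bearing carbon outruns substitution of the C4 methoxy group. Methoxide in methanol is therefore chosen as the base, so that any exchange at C4 is degenerate.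

**Bromine and O-methyl (9 from 8 from 7).** The O–CH3 bond and then the C3–Br bond are cut, leading to 4-hydroxycoumarin 7. Bromination is placed before methylation because the free enol of 7 is by far the most nucleophilic site in the molecule and should take up one equivalent of electrophilic bromine ahead of the prenyl alkene. The enol ether would discriminate less well.

**Pyranone ring (7 from 5 and 6).** The C2–C3 and C2–O1 bonds are cut, which removes one carbon as diethyl carbonate (6) and leaves 2-hydroxyacetophenone 5. This is the standard entry to 4-hydroxycoumarins and needs only a free ortho-hydroxyl and a methyl ketone.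

**Prenyl group and ring A (5 from 3 and 4; 3 from 2 from 1).** The aryl–CH2 bond is cut to aryl bromide 3 and prenylboronate 4. Direct C-prenylation of 2,4-dihydroxyacetophenone (1) would scatter the group over C3, C5 and oxygen; a bromine atom marks C5 unambiguously. Bromide 3 comes from 1 by bromination to 2 and selective protection of the non-chelated 4-hydroxyl.

## Roads not taken

**Alternative 1:** Ring A by benzannulation of a furylketene. The cut removes three bonds of ring A (C3a–C4, C4–C5, C6–C7). In the forward step the furyl diazo ketone A2 undergoes photochemical Wolff rearrangement to a furylketene, which combines with the prenyl siloxyalkyne A3 by [2+2] cycloaddition, 4π opening and 6π closure onto the furan β-carbon, giving the 4-hydroxybenzofuran A1.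
- Merits: the route is convergent, the prenyl/oxygen pattern of ring A is fixed by the polarity of the alkyne, and the prenyl group never meets a halogenating agent. In ring A regiocontrol it is better than the bromination and cross-coupling of the chosen plan.
- Weak points: A1 carries an extra hydroxyl at C4 that the target lacks, so triflation and reduction must follow. A2 already contains the 2-aryl-3-methoxyfuran, so the hardest part of the molecule is only moved into the starting material. A3 is a sensitive ynol ether.
- Comparison: the chosen plan sets against the better regiocontrol a ring-forming step that builds the furan itself and leaves a useful carboxyl handle instead of a superfluous hydroxyl, and a shorter sequence overall.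

**Alternative 2:** Intramolecular Wittig closure with an α-methoxy ylide. The cut is the C2=C3 bond. Triethylamine would convert the α-methoxybenzylphosphonium salt A5 into its ylide, which olefinates the neighbouring aryl ester carbonyl and closes the furan ring to the bis(silyl) ether A4.
- Merits: rings A and B are joined by a simple esterification, both the C2 aryl group and the C3 methoxy group are set in the ring-forming event, and no transition metal or high temperature is needed. In convergence this road is at least equal to the chosen plan and may be shorter, since it merges the work of the ring contraction and the biaryl coupling.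
- Weak points: A5 must be made from an acetal or α-halo ether through an oxocarbenium ion next to an aryl ester, silyl ethers and a prenyl group. α-Alkoxy ylides are unstabilised and moisture-sensitive, and their olefination of ester carbonyls to a tetrasubstituted enol ether is far less documented than that of the parent benzylic ylides.
- Comparison: the chosen plan sets against the higher convergence that all of its intermediates are stable coumarins from classical chemistry, that the ring-closing bond is a C–O bond and not a hindered C=C bond, and that no α-alkoxy phosphonium salt is required.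

**Alternative 3:** Ring B by benzannulation on the benzofuran. The cut removes C1'–C2', C2'–C3' and C4'–C5'. The dienyl diazo ketone A7 would undergo Wolff rearrangement to a vinylketene that combines with methoxyacetylene A8 by [2+2] cycloaddition, 4π opening and 6π closure, giving A6 with the 2'-hydroxyl already free.
- Merits: the regiochemistry of ring B is unambiguous, one protecting group is saved, and the hot palladium coupling with a hindered bromide is avoided. In these respects it is better than the chosen plan.
- Weak points: A7 requires a fully built 3-methoxybenzofuran with a carbon handle at C2, which is exactly what the chosen plan delivers as acid 12, plus several homologation steps. A8 is volatile and polymerises readily. A ketene is generated by light beside an electron-rich benzofuran and a nucleophilic alkene.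
- Comparison: the chosen plan sets against these advantages that ring B is bought complete and attached in one step, so its step economy is clearly better.

Key step: step 7

Assumption: the prenyl group is delivered from the commercial pinacol boronate 4 rather than from 1-bromo-3-methylbut-2-ene, because the boronate allows ligand control of linear against branched coupling.

## Route

Step 1
Reactants: 1 2,4-dihydroxyacetophenone
Product: 2 5-bromo-2,4-dihydroxyacetophenone
Conditions: Br2 (1.0 equiv), AcOH, 20 °C
Reagents that add atoms: bromine, BrBr
Why: Electrophilic aromatic bromination; C5 is para to the 2-hydroxyl, ortho to the 4-hydroxyl and less hindered than C3 between the two hydroxyls, so one equivalent should give the 5-bromo compound, which can be crystallised from minor 3-bromo and dibromo material.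

Step 2
Reactants: 2 5-bromo-2,4-dihydroxyacetophenone
Product: 3 5-bromo-2-hydroxy-4-(methoxymethoxy)acetophenone
Conditions: MOMCl (1.1 equiv), K2CO3, acetone, 0 °C to 20 °C
Reagents that add atoms: chloromethyl methyl ether, COCCl
Why: Williamson-type MOM protection; the 2-hydroxyl is held in a hydrogen bond to the acetyl carbonyl and is much less acidic and nucleophilic than the 4-hydroxyl, so mild base and one equivalent of reagent should etherify O4 only.

Step 3
Reactants: 3 5-bromo-2-hydroxy-4-(methoxymethoxy)acetophenone; 4 4,4,5,5-tetramethyl-2-(3-methylbut-2-enyl)-1,3,2-dioxaborolane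
Product: 5 2-hydroxy-4-(methoxymethoxy)-5-(3-methylbut-2-enyl)acetophenone
Conditions: PdCl2(NHC)(3-chloropyridine) (3 mol%; NHC = 1,3-bis[2,6-di(pentan-3-yl)phenyl]imidazol-2-ylidene), KOH (aq, 5 M), THF, 70 °C
Reagents that add atoms: none
Why: Suzuki–Miyaura coupling of an allylboronate; the allylpalladium σ-isomers interconvert and the bulky carbene ligand makes reductive elimination from the primary terminus the faster path, the documented way to obtain the linear prenyl arene from this boronate. The phenol is carried as its phenoxide, and the MOM ether and the ketone are stable to aqueous KOH.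

Step 4
Reactants: 5 2-hydroxy-4-(methoxymethoxy)-5-(3-methylbut-2-enyl)acetophenone; 6 diethyl carbonate
Product: 7 4-hydroxy-7-(methoxymethoxy)-6-(3-methylbut-2-enyl)coumarin
Conditions: NaH (4 equiv), toluene, 110 °C; then HCl (aq, 1 M), 0 °C, to pH 3
Reagents that add atoms: none
Why: Claisen condensation of the ketone enolate with diethyl carbonate followed by lactonisation onto the phenoxide, the standard route from 2-hydroxyacetophenones to 4-hydroxycoumarins; formation of the stabilised sodium enolate of 7 drives it, and the brief cold acidification should leave the MOM ether intact.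

Step 5
Reactants: 7 4-hydroxy-7-(methoxymethoxy)-6-(3-methylbut-2-enyl)coumarin
Product: 8 3-bromo-4-hydroxy-7-(methoxymethoxy)-6-(3-methylbut-2-enyl)coumarin
Conditions: NBS (1.0 equiv), MeCN, 0 °C, dark
Reagents that add atoms: N-bromosuccinimide, O=C1CCC(=O)N1Br
Why: Electrophilic α-halogenation of a cyclic 1,3-dicarbonyl enol; C3 of a 4-hydroxycoumarin should capture electrophilic bromine rapidly at 0 °C, whereas the trisubstituted alkene needs a trapping nucleophile or a radical chain (excluded by the aprotic medium and the dark) and C8 of the aryl ether ring is far less nucleophilic. No acid is released, so the MOM ether is safe.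

Step 6
Reactants: 8 3-bromo-4-hydroxy-7-(methoxymethoxy)-6-(3-methylbut-2-enyl)coumarin
Product: 9 3-bromo-4-methoxy-7-(methoxymethoxy)-6-(3-methylbut-2-enyl)coumarin
Conditions: Me2SO4 (1.5 equiv), K2CO3, acetone, 56 °C
Reagents that add atoms: dimethyl sulfate, COS(=O)(=O)OC
Why: O-alkylation of the ambident 4-hydroxycoumarin anion with a hard electrophile, the standard way to 4-methoxycoumarins; C-alkylation is disfavoured at the bromine-bearing C3, and any 2-methoxychromone isomer from alkylation at the lactone oxygen would be removed by chromatography.

Step 7
Reactants: 9 3-bromo-4-methoxy-7-(methoxymethoxy)-6-(3-methylbut-2-enyl)coumarin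
Product: 12 3-methoxy-6-(methoxymethoxy)-5-(3-methylbut-2-enyl)benzofuran-2-carboxylic acid, via ring-opened bromoacrylate phenoxide 10 (not isolated), via benzofuran methyl ester 11 (not isolated)
Conditions: NaOMe (4 equiv), MeOH (dry), 65 °C; then H2O, 65 °C; then HCl (aq, 1 M), 0 °C, to pH 3
Reagents that add atoms: water, O; sodium methoxide, [Na+].[O-]C (its methoxy group is present in 10 and 11 only and is lost again on saponification)
Why: Methoxide adds to the lactone carbonyl of 9 and expels the phenoxide, giving the sodium salt of the (Z)-bromoacrylate 10, in which aryl group and ester stay cis so that the phenoxide sits beside the bromine-bearing carbon. The phenoxide oxygen then bonds to that carbon and bromide leaves (nucleophilic vinylic substitution, formally a 5-endo-trig addition–elimination), so coumarin C3 becomes benzofuran C2, C4 with its methoxy group becomes C3 and the former C2 carbonyl remains as the ester of 11; water added afterwards saponifies 11 to the carboxylate of 12. The closest known reaction is the Perkin rearrangement (coumarin–benzofuran ring contraction) of 3-halocoumarins, routine with 4-alkyl and 4-aryl substituents but sparsely documented with 4-alkoxy groups, which is why the base is matched to the substituent. The one ring closed is the furan, by an oxygen nucleophile within a five-atom array, and no stereocentre is formed. The selectivity needed is ring closure over loss of the C4 methoxy group by addition–elimination: with methoxide in dry methanol any exchange at C4 returns the same compound, and hydroxide is admitted only once the aromatic benzofuran, no longer a vinylogous carbonate, has formed. Conjugate addition of alkoxide at C4, which diverts 4-unsubstituted 3-bromocoumarins, is here unproductive and reversible because C4 already bears the alkoxy group. The aryl MOM ether and the prenyl group are inert to alkoxide, and the cold acidification is kept brief to spare the acetal.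

Step 8
Reactants: 13 2-bromo-5-methoxyphenol
Product: 14 1-bromo-4-methoxy-2-(methoxymethoxy)benzene
Conditions: NaH, THF, 0 °C; MOMCl, 0 °C to 20 °C
Reagents that add atoms: chloromethyl methyl ether, COCCl
Why: Williamson-type MOM protection of a sodium phenoxide; it keeps the ortho phenol from interfering with palladium in step 9 and lets both phenols be released together at the end.

Step 9
Reactants: 12 3-methoxy-6-(methoxymethoxy)-5-(3-methylbut-2-enyl)benzofuran-2-carboxylic acid; 14 1-bromo-4-methoxy-2-(methoxymethoxy)benzene
Product: 15 3-methoxy-2-[4-methoxy-2-(methoxymethoxy)phenyl]-6-(methoxymethoxy)-5-(3-methylbut-2-enyl)benzofuran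
Conditions: Pd[P(t-Bu)3]2 (5 mol%), n-Bu4NCl, Cs2CO3, DMF, 170 °C (microwave, short reaction time)
Reagents that add atoms: none
Why: Palladium-catalysed decarboxylative cross-coupling of a heteroaromatic 2-carboxylic acid with an aryl bromide, documented for benzofuran-2-carboxylic acids that carry a C3 substituent; oxidative addition of 14 to zerovalent palladium, palladation at the electron-rich C2, loss of CO2 and reductive elimination form the C2–C1' bond, and the C3 methoxy group blocks competing C3 arylation. The basic medium spares the MOM ethers and the trisubstituted alkene is a poor Heck acceptor.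

Step 10
Reactants: 15 3-methoxy-2-[4-methoxy-2-(methoxymethoxy)phenyl]-6-(methoxymethoxy)-5-(3-methylbut-2-enyl)benzofuran
Product: 16 2-(2-hydroxy-4-methoxyphenyl)-3-methoxy-5-(3-methylbut-2-enyl)benzofuran-6-ol
Conditions: HCl (aq, 3 M), MeOH, 50 °C
Reagents that add atoms: none
Why: Acid-catalysed methanolysis of the two MOM acetals, the usual last step for prenylated phenols; dilute acid and moderate temperature are chosen because addition of the freed C6 hydroxyl to the prenyl alkene needs more forcing acid, and the aromatic 3-methoxy group is not an acetal and should stay.

## Compound list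

1 | 2,4-dihydroxyacetophenone | CC(=O)c1ccc(O)cc1O | starting material
2 | 5-bromo-2,4-dihydroxyacetophenone | CC(=O)c1cc(Br)c(O)cc1O | intermediate
3 | 5-bromo-2-hydroxy-4-(methoxymethoxy)acetophenone | CC(=O)c1cc(Br)c(OCOC)cc1O | intermediate
4 | 4,4,5,5-tetramethyl-2-(3-methylbut-2-enyl)-1,3,2-dioxaborolane (prenylboronic acid pinacol ester) | CC(C)=CCB1OC(C)(C)C(C)(C)O1 | starting material
5 | 2-hydroxy-4-(methoxymethoxy)-5-(3-methylbut-2-enyl)acetophenone | CC(=O)c1cc(CC=C(C)C)c(OCOC)cc1O | intermediate
6 | diethyl carbonate | CCOC(=O)OCC | starting material
7 | 4-hydroxy-7-(methoxymethoxy)-6-(3-methylbut-2-enyl)coumarin | Oc1cc(=O)oc2cc(OCOC)c(CC=C(C)C)cc12 | intermediate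
8 | 3-bromo-4-hydroxy-7-(methoxymethoxy)-6-(3-methylbut-2-enyl)coumarin | Oc1c(Br)c(=O)oc2cc(OCOC)c(CC=C(C)C)cc12 | intermediate
9 | 3-bromo-4-methoxy-7-(methoxymethoxy)-6-(3-methylbut-2-enyl)coumarin | COc1c(Br)c(=O)oc2cc(OCOC)c(CC=C(C)C)cc12 | intermediate
10 | methyl (Z)-2-bromo-3-[2-hydroxy-4-(methoxymethoxy)-5-(3-methylbut-2-enyl)phenyl]-3-methoxyprop-2-enoate, present as its sodium phenoxide | Br/C(C(=O)OC)=C(\OC)c1cc(CC=C(C)C)c(OCOC)cc1O | intermediate (not isolated)
11 | methyl 3-methoxy-6-(methoxymethoxy)-5-(3-methylbut-2-enyl)benzofuran-2-carboxylate | COc1c(C(=O)OC)oc2cc(OCOC)c(CC=C(C)C)cc12 | intermediate (not isolated)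
12 | 3-methoxy-6-(methoxymethoxy)-5-(3-methylbut-2-enyl)benzofuran-2-carboxylic acid | COc1c(C(=O)O)oc2cc(OCOC)c(CC=C(C)C)cc12 | intermediate
13 | 2-bromo-5-methoxyphenol | COc1ccc(Br)c(O)c1 | starting material
14 | 1-bromo-4-methoxy-2-(methoxymethoxy)benzene | COCOc1cc(OC)ccc1Br | intermediate
15 | 3-methoxy-2-[4-methoxy-2-(methoxymethoxy)phenyl]-6-(methoxymethoxy)-5-(3-methylbut-2-enyl)benzofuran | COc1ccc(-c2oc3cc(OCOC)c(CC=C(C)C)cc3c2OC)c(OCOC)c1 | intermediate
16 | 2-(2-hydroxy-4-methoxyphenyl)-3-methoxy-5-(3-methylbut-2-enyl)benzofuran-6-ol | COc1ccc(-c2oc3cc(O)c(CC=C(C)C)cc3c2OC)c(O)c1 | target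

## Step count and least certain steps

Total step count: 10. Longest linear sequence: 9 steps (steps 1 to 7, 9 and 10, from 1); step 8 is a one-step side branch.

**Step 7 (key step).** The closure may be slow or fail because the bromine-bearing carbon is the electron-rich end of a push–pull alkene into which the C4 methoxy group donates. The ring-opened phenoxide would then persist and simply re-lactonise to 9 on acidification, or lose bromine by halophilic attack of alkoxide. Premature entry of water would allow demethoxylation at C4. Heating in a sealed vessel is the first adjustment.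

The fallback abandons the contraction and builds the furan ring by a Dieckmann-type condensation.
- It sets out from boronate 4 and commercial methyl 5-bromo-2,4-dihydroxybenzoate F1.
- MOM protection of the non-chelated hydroxyl (MOMCl, K2CO3, acetone) would give methyl 5-bromo-2-hydroxy-4-(methoxymethoxy)benzoate F2.
- Coupling with 4 under the conditions of step 3 would give methyl 2-hydroxy-4-(methoxymethoxy)-5-(3-methylbut-2-enyl)benzoate F3.
- O-alkylation with methyl bromoacetate (K2CO3, acetone) would give methyl 2-(2-methoxy-2-oxoethoxy)-4-(methoxymethoxy)-5-(3-methylbut-2-enyl)benzoate F4.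
- NaOMe in MeOH would close it to methyl 3-hydroxy-6-(methoxymethoxy)-5-(3-methylbut-2-enyl)benzofuran-2-carboxylate F5.
- Dimethyl sulfate and K2CO3 would methylate the enol to ester 11, where the route is rejoined; saponification gives 12.

**Step 9.** Protodecarboxylation of 12 may outrun the coupling, oxidative addition of the hindered, electron-rich bromide 14 may be sluggish, and palladium hydride at 170 °C may move the prenyl double bond into conjugation with the ring. The fallback separates the two events and sets out from 12. Catalytic protodecarboxylation (Ag2CO3, AcOH, DMSO, 120 °C) would give 3-methoxy-6-(methoxymethoxy)-5-(3-methylbut-2-enyl)benzofuran F6. Direct C2–H arylation of F6 with 14 (Pd(OAc)2, PCy3·HBF4, pivalic acid, K2CO3, DMA, 100 °C) would return to the route at 15.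

**Step 3.** Reductive elimination through the tertiary allyl terminus would erode the linear selectivity and give the 1,1-dimethylallyl isomer, and the boronate may suffer protodeboronation in hot aqueous base. The fallback introduces a symmetrical allyl group and corrects it by metathesis. From 3, coupling with allylboronic acid pinacol ester (Pd(PPh3)4, CsF, THF, 65 °C) would give 5-allyl-2-hydroxy-4-(methoxymethoxy)acetophenone F7. Cross-metathesis of F7 with 2-methylbut-2-ene (second-generation Grubbs catalyst, RuCl2(H2IMes)(PCy3)(=CHPh), CH2Cl2, 40 °C) would return to the route at 5.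

**Step 5.** Electrophilic bromine may be taken up by the prenyl double bond (with capture of the bromonium ion by the neighbouring acetal oxygen) or a second time at C3. The fallback defers the prenyl group until no halogenating agent remains to be used.
- From 3, condensation with 6 as in step 4 would give 6-bromo-4-hydroxy-7-(methoxymethoxy)coumarin F8.
- NBS would give 3,6-dibromo-4-hydroxy-7-(methoxymethoxy)coumarin F9.
- Dimethyl sulfate and K2CO3 would give 3,6-dibromo-4-methoxy-7-(methoxymethoxy)coumarin F10.
- NaOMe in dry MeOH would contract F10 through methyl (Z)-2-bromo-3-[5-bromo-2-hydroxy-4-(methoxymethoxy)phenyl]-3-methoxyprop-2-enoate F11 to methyl 5-bromo-3-methoxy-6-(methoxymethoxy)benzofuran-2-carboxylate F12; only the vinylic bromide is displaced.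
- Coupling of F12 with 4 under the conditions of step 3 would return to the route at ester 11, which the aqueous base saponifies to 12.

**Step 10.** Protonation of the prenyl alkene and addition of the freed C6 hydroxyl (chroman formation), or hydration of the alkene, may accompany acetal cleavage. The fallback replaces Brønsted-acid solvolysis by silylative cleavage. From 15, TMSOTf and 2,2'-bipyridyl (MeCN, 0 °C) would give the bis(trimethylsilyl) ether 3-methoxy-2-[4-methoxy-2-(trimethylsilyloxy)phenyl]-5-(3-methylbut-2-enyl)-6-(trimethylsilyloxy)benzofuran F13. Water at neutral pH then hydrolyses F13 to 16.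

## Further compounds

F1 | step 7 | methyl 5-bromo-2,4-dihydroxybenzoate | COC(=O)c1cc(Br)c(O)cc1O
F2 | step 7 | methyl 5-bromo-2-hydroxy-4-(methoxymethoxy)benzoate | COC(=O)c1cc(Br)c(OCOC)cc1O
F3 | step 7 | methyl 2-hydroxy-4-(methoxymethoxy)-5-(3-methylbut-2-enyl)benzoate | COC(=O)c1cc(CC=C(C)C)c(OCOC)cc1O
F4 | step 7 | methyl 2-(2-methoxy-2-oxoethoxy)-4-(methoxymethoxy)-5-(3-methylbut-2-enyl)benzoate | COC(=O)COc1cc(OCOC)c(CC=C(C)C)cc1C(=O)OC
F5 | step 7 | methyl 3-hydroxy-6-(methoxymethoxy)-5-(3-methylbut-2-enyl)benzofuran-2-carboxylate | COC(=O)c1oc2cc(OCOC)c(CC=C(C)C)cc2c1O
F6 | step 9 | 3-methoxy-6-(methoxymethoxy)-5-(3-methylbut-2-enyl)benzofuran | COc1coc2cc(OCOC)c(CC=C(C)C)cc12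
F7 | step 3 | 5-allyl-2-hydroxy-4-(methoxymethoxy)acetophenone | CC(=O)c1cc(CC=C)c(OCOC)cc1O
F8 | step 5 | 6-bromo-4-hydroxy-7-(methoxymethoxy)coumarin | Oc1cc(=O)oc2cc(OCOC)c(Br)cc12
F9 | step 5 | 3,6-dibromo-4-hydroxy-7-(methoxymethoxy)coumarin | Oc1c(Br)c(=O)oc2cc(OCOC)c(Br)cc12
F10 | step 5 | 3,6-dibromo-4-methoxy-7-(methoxymethoxy)coumarin | COc1c(Br)c(=O)oc2cc(OCOC)c(Br)cc12
F11 | step 5 | methyl (Z)-2-bromo-3-[5-bromo-2-hydroxy-4-(methoxymethoxy)phenyl]-3-methoxyprop-2-enoate | Br/C(C(=O)OC)=C(\OC)c1cc(Br)c(OCOC)cc1O
F12 | step 5 | methyl 5-bromo-3-methoxy-6-(methoxymethoxy)benzofuran-2-carboxylate | COc1c(C(=O)OC)oc2cc(OCOC)c(Br)cc12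
F13 | step 10 | 3-methoxy-2-[4-methoxy-2-(trimethylsilyloxy)phenyl]-5-(3-methylbut-2-enyl)-6-(trimethylsilyloxy)benzofuran | COc1ccc(-c2oc3cc(O[Si](C)(C)C)c(CC=C(C)C)cc3c2OC)c(O[Si](C)(C)C)c1
A1 | alternative 1 | 2-[2-(tert-butyldimethylsilyloxy)-4-methoxyphenyl]-3-methoxy-5-(3-methylbut-2-enyl)-6-(triisopropylsilyloxy)benzofuran-4-ol | COc1ccc(-c2oc3cc(O[Si](C(C)C)(C(C)C)C(C)C)c(CC=C(C)C)c(O)c3c2OC)c(O[Si](C)(C)C(C)(C)C)c1
A2 | alternative 1 | 1-{5-[2-(tert-butyldimethylsilyloxy)-4-methoxyphenyl]-4-methoxyfuran-2-yl}-2-diazoethanone | COc1ccc(-c2oc(C(=O)C=[N+]=[N-])cc2OC)c(O[Si](C)(C)C(C)(C)C)c1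
A3 | alternative 1 | triisopropyl(5-methylhex-4-en-1-ynyloxy)silane | CC(C)=CCC#CO[Si](C(C)C)(C(C)C)C(C)C
A4 | alternative 2 | bis(tert-butyldimethylsilyl) ether of the target | COc1ccc(-c2oc3cc(O[Si](C)(C)C(C)(C)C)c(CC=C(C)C)cc3c2OC)c(O[Si](C)(C)C(C)(C)C)c1
A5 | alternative 2 | racemic {[2-{[2-(tert-butyldimethylsilyloxy)-4-methoxybenzoyl]oxy}-4-(tert-butyldimethylsilyloxy)-5-(3-methylbut-2-enyl)phenyl](methoxy)methyl}triphenylphosphonium bromide | COC(c1cc(CC=C(C)C)c(O[Si](C)(C)C(C)(C)C)cc1OC(=O)c1ccc(OC)cc1O[Si](C)(C)C(C)(C)C)[P+](c1ccccc1)(c1ccccc1)c1ccccc1.[Br-]
A6 | alternative 3 | 6-O-triisopropylsilyl ether of the target | COc1ccc(-c2oc3cc(O[Si](C(C)C)(C(C)C)C(C)C)c(CC=C(C)C)cc3c2OC)c(O)c1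
A7 | alternative 3 | (E)-1-diazo-4-[3-methoxy-5-(3-methylbut-2-enyl)-6-(triisopropylsilyloxy)benzofuran-2-yl]but-3-en-2-one | [N-]=[N+]=CC(=O)/C=C/c1oc2cc(O[Si](C(C)C)(C(C)C)C(C)C)c(CC=C(C)C)cc2c1OC
A8 | alternative 3 | methoxyacetylene | COC#C
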